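The numbers in the tables are calculated on assumed constants, noise included.

53.3 % was the mean target over the last teal readings, yet teal began with 2.40 reagent per starting material. Amber, at 1.20 reagent per starting material and 75 °C, levelled at 54.8 %, and green at 37.9 %.

common to all: catalyst 0.50 mM
- amber: starting material 0.050 M; reagent 0.060 M; second substrate 0.050 M; temperature 75 °C; run made earlier
- teal: starting material 0.025 M; reagent 0.060 M; second substrate 0.050 M; temperature 90 °C; run made earlier
- green: starting material 0.10 M; reagent 0.060 M; second substrate 0.050 M; temperature 75 °C; run made earlier
- north: starting material 0.050 M; reagent 0.0600 M; second substrate 0.0500 M; everything together at the start at 60 °C, warmed to 90 °C at 10 h; time 25 h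
- north-west: starting material 0.050 M; reagent 0.0600 M (fed, over 2.5 h); second substrate 0.0500 M; temperature 90 °C; all else is in the flask from the start; the feed brings no volume worth counting; time 25 h
- west: starting material 0.050 M; reagent 0.0600 M (fed, over 10 h); second substrate 0.0500 M; temperature 90 °C; all else is in the flask from the start; the feed brings no volume worth counting; time 25 h
- east: starting material 0.050 M; reagent 0.0600 M; second substrate 0.0500 M; temperature 90 °C; everything together at the start; time 25 h
- south-east: starting material 0.050 M (fed, over 10 h); reagent 0.0600 M; second substrate 0.0500 M; temperature 90 °C; all else is in the flask from the start; the feed brings no volume worth counting; time 25 h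
- north-east: starting material 0.050 M; reagent 0.0600 M (fed, over 10 h); second substrate 0.0500 M; the addition at 60 °C, then warmed to 90 °C; the feed brings no volume worth counting; time 25 h

| run | time / h | target / % | starting material / % |
|---|---|---|---|
| amber | 4.00 | 46.9 | 52.3 |
| amber | 6.00 | 50.1 | 49.4 |
| amber | 10.0 | 55.0 | 45.0 |
| amber | 15.0 | 53.7 | 45.8 |
| amber | 20.0 | 54.9 | 46.4 |
| amber | 30.0 | 55.6 | 46.8 |
| amber | 48.0 | 55.0 | 45.7 |
| teal | 0.833 | 33.3 | 66.8 |
| teal | 2.50 | 47.6 | 54.0 |
| teal | 4.00 | 51.6 | 48.5 |
| teal | 6.00 | 52.4 | 47.1 |
| teal | 10.0 | 52.2 | 44.8 |
| teal | 12.0 | 53.2 | 45.4 |
| teal | 15.0 | 55.4 | 44.9 |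
| green | 3.00 | 35.2 | 63.4 |
| green | 4.00 | 37.4 | 62.2 |
| green | 6.00 | 37.9 | 62.8 |
| green | 8.00 | 37.1 | 62.5 |
| green | 12.0 | 38.3 | 61.1 |
| green | 20.0 | 38.1 | 60.3 |
| green | 30.0 | 38.0 | 62.2 |

(scatter of a reading: 1 percentage point)

- what was read earlier has a scatter of 1 percentage point, one standard deviation

1. the flask with the highest amount of target, in percent of the starting material charged ("all alike" if they lie within 1.5 percentage points) (north / north-west / west / east / south-east / north-east / all alike)
2. final target, as a percentage of the starting material charged, in north
3. final target, as a percentage of the starting material charged, in north-west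
4. final target, as a percentage of the starting material charged, in west
5. final target, as a percentage of the starting material charged, in east
6. final target, as a percentage of the starting material charged, in south-east
7. final target, as a percentage of the starting material charged, in north-east

I cleared this up by supposing that reagent has a second way out, and that each reagent not found in target was lost elsewhere. That makes reagent the limiting reagent. Teal gives 15.6 L mol⁻¹ for s, the selectivity factor: target formed per reagent lost elsewhere, divided by the mean c(starting material), taken halfway between charge and end. At 75 °C, amber gives 23.2 L mol⁻¹ and green 21.1 L mol⁻¹, close together although green held twice the starting material. Teal's s at 90 °C is smaller than either.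

The earlier runs had their charges in at the start, and east is made that way at teal's temperature, so I carried teal's s to east, where solving for the target gave me 45.1 %. For north and the fed flasks I made no figure.

The forecast differed from my figure for east. It said “I read the plateaus as equilibrium” and answered all alike: north 42 %, north-west 42 %, west 42 %, east 42 %, south-east 42 %, north-east 42 %.

The flasks gave west as the highest: north 62.8 %, north-west 56.8 %, west 67.0 %, east 44.9 %, south-east 10.1 %, north-east 64.3 %.

    2 reagent → homo dimer (k = 0.320 L mol⁻¹ min⁻¹, Ea = 86.0 kJ mol⁻¹)
    second substrate + reagent + catalyst → catalyst + second product (k = 170 L² mol⁻² min⁻¹, Ea = 59.0 kJ mol⁻¹)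
    starting material + reagent + catalyst → catalyst + target (k = 580 L² mol⁻² min⁻¹, Ea = 49.0 kJ mol⁻¹)
    (constants at 90 °C)

West ended with 0.00566 % of its reagent, and its target gives s = 37.9 L mol⁻¹, larger than teal's 15.6 L mol⁻¹ at the same temperature. The largest single effect on the gap between west and south-east is the step from reagent to homo dimer: without it the gap falls from 57 percentage points to 28 points. For the neighbour that is west with 0.20 M of starting material, west's s gives 26.1 % target. The computed flask gave 27.2 %.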